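No rate constant was given to me, so I read what I needed from the two earlier runs.

in all of them: reagent 0.264 M (fed, over 5.0 h); racemization catalyst 0.60 mM; added ligand 3.3 mM

|  | left-handed substrate | right-handed substrate | remark | time |
|---|---|---|---|---|
| autumn | 0.12 M | 0.12 M | the very flask that is asked about, followed so far |  |
| summer | 0.18 M | 0.18 M | run made earlier |  |
| flask | 0.12 M | 0.12 M |  | 4.0 d |

- autumn (time / h: left-handed substrate / %, right-handed substrate / %): 0.417: 49.1, 49.8; 1.33: 48.5, 48.9; 2.00: 44.9, 50.5; 3.00: 41.6, 50.4; 5.00: 31.9, 48.7; 6.00: 27.9, 48.9; 8.00: 20.8, 48.4
- summer (time / d: left-handed substrate / %, right-handed substrate / %): 0.208: 32.8, 48.5; 0.625: 12.8, 45.3; 1.04: 5.8, 43.2; 1.67: 4.2, 39.1; 2.50: 3.5, 36.0; 3.00: 3.2, 34.0; 4.00: 4.0, 29.6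

(scatter of a reading: 0.5 percentage points)

- reagent is single-handed; left-handed substrate and right-handed substrate are mirror images of each other, charged as a racemate, each of them at the stated concentration
- the analysis behind the earlier runs scatters by 0.5 percentage points, standard deviation
- an excess is the difference of the two amounts in percent of their sum
- an excess is below zero if the other one leads
- the handed part of reagent does not stay in what it makes, so the products of the two hands are mirror images too

- part of the left-handed substrate and right-handed substrate charged together that has reacted at 4.0 d
- excess of left-handed product over right-handed product in the product at 4.0 d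
- excess of right-handed substrate over left-handed substrate among what is left of the two at 4.0 d

1. The bench rule for a racemate and a single-handed reagent says that the fast hand reacts and the flask stops at half conversion. Here the fast hand is the left-handed substrate.

2. One border of that rule shows in a ratio of charges. In the autumn flask the reagent stood at 1.10 of both hands together, which is more than the left hand needs, so the charge of reagent was enough to carry the autumn flask past half. The summer run showed what comes next: between 2.50 d and 4.00 d the left-handed substrate read 3.5% and then 4.0%, while the right-handed substrate fell from 36.0% to 29.6%. I read that as the left hand being refilled from the right in the summer run.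

3. So I followed one left-handed molecule to its fork: it reacts, or it flips to the right hand. Mirror images flip equally fast, so on a plateau the odds of reacting against flipping are right over left, minus one. In the summer run at 2.50 d that gave 9.29, roughly, since the left reading carries a scatter of 0.5 percentage points. Counting one reagent for each substrate reacted, the reagent left in the summer run then was 17.5% of its charge. I assumed the odds follow the reagent, which gave the full-charge odds, the fork odds per fraction of a 0.264 M reagent charge still present, of 53.1, for this catalyst and ligand charge, a reading with that scatter in it. The excess of right-handed substrate is then the odds divided by the odds plus 2.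

4. The forecast called the flask “a slow dynamic kinetic resolution” and gave 73% reacted (66% to 80%), a product excess of 65% (52% to 76%) and a right-handed substrate excess of 89% (78% to 95%). Taking the forecast's conversion, 33.6% of the reagent stays, so my odds were 17.8 and my own right-handed substrate excess 89.9%, beside the forecast's 89%. The thing to watch is right over left against reagent left.

The flask gave 73.4% reacted, a product excess of 62.5% and a right-handed substrate excess of 89.3%, each inside the forecast's range.

    2 racemization catalyst ⇌ resting dimer, settled at all times (K = 82000 M⁻¹)
    reagent + left-handed substrate → left-handed product (k = 2.10 × 10⁻⁴ M⁻¹ s⁻¹)
    left-handed substrate + racemization catalyst ⇌ right-handed substrate + racemization catalyst, rate k3*[racemization catalyst]*[left-handed substrate] forward; the back reaction follows from the equilibrium constant (k = 0.0190 M⁻¹ s⁻¹)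
    racemization catalyst + added ligand ⇌ idle complex, settled at all times (K = 150 M⁻¹)
    reagent + right-handed substrate → right-handed product (k = 9.00 × 10⁻⁶ M⁻¹ s⁻¹)

With 33% of the reagent left at 4.0 d, the full-charge odds give this flask 17.7, hence an excess of right-handed substrate of 89.8%, beside the 89.3% it showed. The neighbour flask changed one setting, reagent at 0.66 M, more than the 0.264 M charged here, and kept 67% of that charge at the same time. Scaled by charge, its odds come to 88.5, so the reckoning gives 97.8%, and that neighbour flask gave 97.6%.

(Readings and results stem from a simulated flask with constants of no real substance; the scatter is artificial.)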